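## The problem

Numbering used throughout (elemane numbering): the ring is C5–C6–C7–C8–C9–C10. C10 carries methyl C14 and vinyl C1=C2. C5 carries C4(=C3H2)–C15H2OH. C7 carries C11(=C13H2)–C12O2H. O6 is the free ring hydroxyl and O8 carries the (S)-3-hydroxy-2-methylpropanoyl group.

1. The target is an elemane seco-acid: one cyclohexane with a quaternary carbon (C10), one CH2 (C9) and four contiguous CH stereocentres (C8, C7, C6, C5), plus one stereocentre in the acyl group.
2. As the SMILES is written, the C10 methyl, the C5 side chain, O6, the C7 side chain and O8 all lie on one face. In the chair with both side chains equatorial, the methyl, O6 and O8 are therefore syn-triaxial, so the configurations at C6 and C8 cannot come from equilibration and must be set kinetically.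
3. At C10, methyl and vinyl are almost the same size, so no reagent approaching a preformed ring will tell them apart. The C10/C5 pair must be made in one concerted event.
4. Once C5 is set it can control C6 by 1,2-induction. C6 can control C7 and C8 only if it is physically tied to the atoms that react.
5. Both side chains are 1,1-disubstituted alkenes joined to the ring through their substituted carbon. Enolate alkylation cannot make such bonds; allyl transposition or alkyne chemistry can.
6. Fragile points: the cis γ-hydroxy acid (O6/C12) lactonises under acid; the O8 ester can migrate to the syn-axial O6; its β-hydroxy acyl group epimerises or eliminates under base; and in any C6-carbonyl intermediate C5–H is both α to the carbonyl and allylic.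
7. The feature that makes the key step possible: O6 and O8 are cis-1,3 on the ring and flank C7, whose substituent is the alkene C11=C13. O6–C6–C7–C11=C13 is a homoallylic alcohol and O6 and O8 can sit on one boron atom. This is exactly the pattern left when C7 is transferred from boron to an aldehyde carbon C8 inside a 1,2-oxaborinine ring (B, O6, C6, C7, C11, C13).

## Retrosynthesis

**Acid last (28 ⇐ 27 ⇐ 26).** The C12 acid is cut back to aldehyde 27 and then to the diethyl acetal and silyl ethers of 26. This is preferred over an ester at C12, which would have to be cleaved next to the O8 ester and would lactonise onto O6 or O8 on the way. The forward steps must be one aqueous acid treatment and one buffered oxidation, so that the hydroxy acid never meets acid, base or fluoride.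

**Ester (26 ⇐ 21 + 24).** The C8–O acyl bond is cut to diol 21 and the silylated Roche acid 24 (from the ester 22). Diol 21 needs no protecting group on O6 because C6 has two branched neighbours and C8 only one. The forward reaction must acylate the less hindered of two axial hydroxyls.

**Key cut (21 ⇐ 20 ⇐ 19 ⇐ 18).** The ring bond C7–C8 is cut together with a shift of the alkene from C11=C13 to C7=C11 and attachment of C13 to boron. This retro-allylboration opens the carbocycle to aldehyde 19, which comes from alcohol 18, a cyclic allylboronic ester whose boron is bound to O6. The neighbouring cuts (C6–C7 or C5–C6 by aldol or ene reactions) would give the equatorial, trans alcohol. This cut instead removes two stereocentres, the ring and the exocyclic methylene at once, and delivers O6 and O8 as one cyclic borate 20. The forward reaction must transfer C7 to C8 within the tether faster than any untethered path.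

**Allylboron unit (18 ⇐ 16 ⇐ 14).** The C11–C13 bond is cut to the (Z)-alkenyl iodide 16 and a borylmethyl donor; 16 comes from propargylic alcohol 14 by directed trans-hydroalumination. The alkyne is preferred over an alkenyl nucleophile because it lets the C6 hydroxyl itself fix the alkene geometry that the oxaborinine ring needs.

**C6–C7 bond and C6 configuration (14 ⇐ 13 ⇐ 11 + 12).** The carbinol is cut back to ynone 13, and this to δ-lactone 11 and 3,3-diethoxypropyne 12. The lactone serves as acyl donor and as the protecting group of O8 in one. Ketone reduction is chosen over alkynyl addition to an aldehyde because Felkin-type hydride delivery gives the C6 configuration that the tether requires, whereas carbon-nucleophile addition gives the opposite one.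

**C5–C10 bond (11 ⇐ 10 ⇐ 8).** The C5–C10 bond is cut by a retro-Ireland–Claisen rearrangement to the achiral ester 8. Its chair transition state sets the quaternary/tertiary pair, and a chiral boron enolate supplies the absolute configuration of the whole synthesis. The forward reaction needs one enolate geometry and good facial selectivity.

**Building blocks (8 ⇐ 3 + 4; 3 ⇐ 1).** Ester 8 falls apart into allylic alcohol 3 and itaconic anhydride 4, whose five carbons are exactly C15, C4, C3, C5 and C6 at the right oxidation pattern. Alcohol 3 comes from the commercial alkyne 1 by carboalumination.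

## Roads not taken

**Alternative 1:** (the most obvious, biomimetic cut) C5–C10 is cut by a retro-Cope rearrangement to the ten-membered (1(10)E,4Z)-germacradiene A1. Heating would give the elemane triol acid A2, which would then be acylated at O8. This is not chosen for three reasons. The medium ring with its all-cis C6/C7/C8 triad would have to be made first and has no element that controls that triad. The Cope equilibrium must fight the syn-triaxial strain of the product. The several chair-like conformers of the ring leave the relation between the new C5/C10 pair and C6–C8 uncontrolled. The chosen plan makes the six-membered ring directly and reads every stereocentre from its neighbour.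

**Alternative 2:** C10–C1 is cut to the cyclohexenone A3. Vinyl cuprate would add trans to the C5 substituent to give ketone A4, and hydride would then attack C8 from the face opposite the axial methyl. The logic for C10 and C8 is sound. However, A3 already contains C5, C6 and C7, must carry two alkenyl groups that enolate chemistry cannot install, is a β-silyloxy ketone prone to elimination and aromatisation, and leaves the C6 configuration to a separate inversion. The run-up would be longer than the whole chosen route.

**Alternative 3:** (dearomatisation) Birch reduction and methylation of 3,5-dimethoxybenzoic acid A5 would give diene acid A6, which has the C6/C8 oxygens and the quaternary C10 in one step from a cheap arene. It is not chosen because A6 is achiral and must be desymmetrised. C5 and C7 would each need an sp2 carbon attached to the α-carbon of a 1,3-dione, for which no dependable method exists. The carboxyl-to-vinyl change costs three steps, and reduction of a 2-substituted 1,3-dione to the syn-diaxial diol is unsolved.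

Key step: step 11

**Assumptions.**
- The SMILES is read as written: C10 methyl, C5 side chain, O6, C7 side chain and O8 all cis (6β-OH, 8β-acyloxy); the route is built for this isomer.
- The bromoborane/triethylamine pair in toluene–hexane is taken to give the E(O) boron enolate of 8, and the (R,R) reagent to give (2R,3S)-10; should the facial sense prove opposite, the (S,S) reagent is used.

## Route

Step 1
Reactants: 1 tert-butyl(but-3-yn-1-yloxy)dimethylsilane
Product: 3 (2E)-5-(tert-butyldimethylsilyloxy)-3-methylpent-2-en-1-ol, via alkenylalane 2 (not isolated)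
Conditions: Me3Al, Cp2ZrCl2 (cat.), CH2Cl2, 0 → 23 °C; then n-BuLi, (CH2O)n, THF, −30 → 23 °C
Reagents that add atoms: trimethylaluminium C[Al](C)C; formaldehyde (from paraformaldehyde) C=O
Why: Zirconium-catalysed carboalumination (Negishi) adds methyl and aluminium syn across the terminal alkyne with aluminium at the terminus; the alanate is hydroxymethylated with retention, so the (E)-trisubstituted allylic alcohol should result.

Step 2
Reactants: 3 (E)-allylic alcohol; 4 itaconic anhydride
Product: 5 itaconic acid 4-monoester of 3 (free acrylic acid)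
Conditions: toluene, 80 °C, no base
Reagents that add atoms: none
Why: Alcoholysis of itaconic anhydride occurs at the non-conjugated, less hindered carbonyl and gives the 4-monoester; base is left out so that the exocyclic alkene does not move into the ring.

Step 3
Reactants: 5 monoester acid
Product: 7 (E)-allylic 3-(hydroxymethyl)but-3-enoate, via mixed carbonic anhydride 6 (not isolated)
Conditions: i-BuOCOCl, N-methylmorpholine, THF, −15 °C; then NaBH4, THF/H2O, −15 → 0 °C
Reagents that add atoms: none
Why: Mixed-anhydride activation followed by borohydride reduces a carboxylic acid beside an ester; short contact at low temperature should limit lactonisation of the γ-hydroxy ester.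

Step 4
Reactants: 7 hydroxy ester
Product: 8 (E)-allylic 3-[(triisopropylsilyloxy)methyl]but-3-enoate
Conditions: i-Pr3SiCl, imidazole, CH2Cl2, 23 °C
Reagents that add atoms: chlorotri(propan-2-yl)silane CC(C)[Si](Cl)(C(C)C)C(C)C
Why: Standard silylation of a primary allylic alcohol; the bulky silyl ether must outlast the later removal of the primary tert-butyldimethylsilyl ether.

Step 5
Reactants: 8 allylic ester
Product: 10 (2R,3S)-3-[2-(tert-butyldimethylsilyloxy)ethyl]-3-methyl-2-[3-(triisopropylsilyloxy)prop-1-en-2-yl]pent-4-enoic acid, via boron ketene acetal 9 (not isolated)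
Conditions: (4R,5R)-2-bromo-1,3-bis{[3,5-bis(trifluoromethyl)phenyl]sulfonyl}-4,5-diphenyl-1,3,2-diazaborolidine (1.2 equiv, prepared beforehand), Et3N, toluene/hexane, −78 °C; then 4 °C, several days; H2O
Reagents that add atoms: none
Why: Enantioselective Ireland–Claisen rearrangement through a chiral boron ketene acetal, a reaction type established for geranyl-type esters of but-3-enoic acids; in the chair transition state the (E)-alkene puts the C10 methyl axial and the E(O) enolate puts the alkenyl group axial, which gives the C5 side chain cis to the methyl, and the diazaborolidine selects the enantiotopic faces.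

Step 6
Reactants: 10 acid
Product: 11 (3R,4S)-4-ethenyl-4-methyl-3-[3-(triisopropylsilyloxy)prop-1-en-2-yl]oxan-2-one (δ-lactone O8–C6)
Conditions: camphorsulfonic acid (10 mol %), MeOH/CH2Cl2, 0 °C; then toluene, 50 °C
Reagents that add atoms: none
Why: Acidic methanolysis removes the primary tert-butyldimethylsilyl ether much faster than the triisopropylsilyl ether, and the δ-hydroxy acid lactonises (helped by the quaternary carbon); the lactone protects O8 and activates C6 as an acyl donor.

Step 7
Reactants: 11 lactone; 12 3,3-diethoxyprop-1-yne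
Product: 13 (5R,6S)-1,1-diethoxy-6-ethenyl-8-hydroxy-6-methyl-5-[3-(triisopropylsilyloxy)prop-1-en-2-yl]oct-2-yn-4-one
Conditions: 12, n-BuLi, THF, −78 °C; CeCl3; then 11, −78 °C; aq. NH4Cl
Reagents that add atoms: none
Why: Alkynyl addition to a δ-lactone stops at the lactolate and gives the hydroxy ynone on work-up; the weakly basic cerium acetylide should spare the epimerisable C5–H.

Step 8
Reactants: 13 hydroxy ynone
Product: 14 (4S,5R,6S)-1,1-diethoxy-6-ethenyl-6-methyl-5-[3-(triisopropylsilyloxy)prop-1-en-2-yl]oct-2-yne-4,8-diol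
Conditions: LiBH(s-Bu)3 (2.5 equiv), THF, −78 °C; then NaOH, H2O2
Reagents that add atoms: none
Why: Felkin–Anh 1,2-reduction of an α-branched ynone by a bulky hydride: hydride enters anti to the quaternary C10, which sets C6 so that O6 will lie on the ring face of the C5 side chain (ring–chain tautomerism of 13 does not matter because the alkoxide is open-chain).

Step 9
Reactants: 14 propargylic diol
Product: 16 (2Z,4S,5R,6S)-1,1-diethoxy-6-ethenyl-2-iodo-6-methyl-5-[3-(triisopropylsilyloxy)prop-1-en-2-yl]oct-2-ene-4,8-diol, via cyclic alkenylalanate 15 (not isolated)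
Conditions: NaAlH2(OCH2CH2OMe)2, THF, 0 °C; then I2, THF, −78 °C
Reagents that add atoms: iodine II
Why: Alkoxide-directed trans-hydroalumination of a propargylic alcohol delivers hydride to C7 and aluminium to C11 in a five-membered oxa-aluminacycle; iodinolysis with retention gives the alkenyl iodide with C6 and iodine cis.

Step 10
Reactants: 16 iodo diol
Product: 18 (6R)-4-(diethoxymethyl)-6-{(1R,2S)-2-ethenyl-4-hydroxy-2-methyl-1-[3-(triisopropylsilyloxy)prop-1-en-2-yl]butyl}-3,6-dihydro-2H-1,2-oxaborinin-2-ol, via pinacol allylboronate 17 (not isolated)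
Conditions: CH2(Bpin)2, Pd[P(t-Bu)3]2 (5 mol %), KOH (aq), 1,4-dioxane, 23 °C; then NaIO4, NH4OAc, acetone/H2O, 23 °C
Reagents that add atoms: bis(pinacolato)diborylmethane CC1(C)OB(CB2OC(C)(C)C(C)(C)O2)OC1(C)C; water O
Why: Suzuki–Miyaura coupling of a gem-diborylmethane transfers one borylmethyl group to the alkenyl iodide with retention of geometry; periodate cleavage of the pinacol ester frees the boronic acid, which closes onto the cis-disposed O6–H to the six-membered hemiboronic ester.

Step 11
Reactants: 18 cyclic allylboronic ester with free primary alcohol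
Product: 21 (1R,2R,3S,4R,5S)-2-(3,3-diethoxyprop-1-en-2-yl)-5-ethenyl-5-methyl-4-[3-(triisopropylsilyloxy)prop-1-en-2-yl]cyclohexane-1,3-diol, via aldehyde 19 (not isolated), via cyclic borate 20 (not isolated)
Conditions: Dess–Martin periodinane, NaHCO3, CH2Cl2, 0 °C; then toluene, 4 Å molecular sieves, 23 → 80 °C; then MeOH/H2O, 23 °C
Reagents that add atoms: none
Why: Proposed new method: oxidation of the primary alcohol gives aldehyde 19, whose carbonyl oxygen binds the boron already held by O6 in the 1,2-oxaborinine ring, and C7 (the γ-carbon of the unit B–C13–C11=C7) is transferred to C8 while C11=C13 becomes the exocyclic methylene; the closest known reaction types are the intramolecular allylboration of tethered aldehydes and the addition of cyclic, oxygen-tethered allylboronic esters to aldehydes, and their combination to close a carbocycle is what is new. The cyclohexane closes by C7–C8 bond formation, 6-exo-trig at the carbonyl; the six-membered boron array (B, O8, C8, C7, C11, C13) shares B, C13, C11 and C7 with the oxaborinine ring and must therefore be a boat inside a bicyclo[2.2.2]octane-like transition state. C7 is controlled by C6: the ring holds the O6–C6–C7=C11 torsion near zero and only the C5 chain on C6 can reach the reacting face, so C8 adds on that face and C11 ends cis to O6, the opposite of what allylic 1,3-strain gives in an untethered allylboron compound. C8 is controlled by the boron: its oxygen is bound to the same boron as O6, so O8 must end cis-1,3 to O6. The product leaves as the cyclic borate 20 of the syn-diaxial diol, which mild solvolysis turns into 21. The step needs the tethered path to beat untethered allyl transfer and hemiacetal formation between O6 and C8; both are excluded while O6 stays on boron, which has no other chelating ligand once pinacol is gone, and the sieves keep it there. The cost is imperfect overlap of the ring C13–B bond with the C7=C11 π bond and a syn-axial contact of the C10 methyl with O6 and O8 in the chair-like carbocycle, hence the heating.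

Step 12
Reactants: 22 methyl (2S)-3-hydroxy-2-methylpropanoate
Product: 23 methyl (2S)-3-(tert-butyldimethylsilyloxy)-2-methylpropanoate
Conditions: t-BuMe2SiCl, imidazole, CH2Cl2, 23 °C
Reagents that add atoms: tert-butylchlorodimethylsilane CC(C)(C)[Si](C)(C)Cl
Why: Standard silylation of the primary alcohol; the stereocentre is not touched.

Step 13
Reactants: 23 silylated ester
Product: 24 (2S)-3-(tert-butyldimethylsilyloxy)-2-methylpropanoic acid
Conditions: LiOH, THF/H2O, 0 °C; then HCl (aq) to pH 3
Reagents that add atoms: lithium hydroxide [Li+].[OH-]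
Why: Saponification at 0 °C; with the β-oxygen silylated, elimination and epimerisation should be slow against hydrolysis.

Step 14
Reactants: 21 diol; 24 acid
Product: 26 C8 ester (1R,2S,3S,4R,5S)-2-(3,3-diethoxyprop-1-en-2-yl)-5-ethenyl-3-hydroxy-5-methyl-4-[3-(triisopropylsilyloxy)prop-1-en-2-yl]cyclohexyl (2S)-3-(tert-butyldimethylsilyloxy)-2-methylpropanoate, via mixed anhydride 25 (not isolated)
Conditions: 24, 2,4,6-Cl3C6H2COCl, Et3N, THF, 23 °C; then 21, DMAP, toluene, 0 → 23 °C
Reagents that add atoms: none
Why: Yamaguchi esterification; the C8 hydroxyl has one CH2 neighbour whereas the C6 hydroxyl lies between two branched carbons, so acylation (and any acyl migration between the syn-axial oxygens) should favour O8.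

Step 15
Reactants: 26 silylated acetal ester
Product: 27 (1R,2S,3S,4R,5S)-5-ethenyl-3-hydroxy-4-(3-hydroxyprop-1-en-2-yl)-5-methyl-2-(3-oxoprop-1-en-2-yl)cyclohexyl (2S)-3-hydroxy-2-methylpropanoate
Conditions: HF (48% aq), MeCN, 0 → 23 °C
Reagents that add atoms: water O
Why: Aqueous HF cleaves both primary silyl ethers and hydrolyses the acrolein acetal in one operation; no base is present, so the ester neither migrates nor eliminates, and with C12 still an aldehyde no lactone can form.

Step 16
Reactants: 27 triol enal
Product: 28 target, 2-[(1S,2S,3R,4S,6R)-4-ethenyl-2-hydroxy-6-{[(2S)-3-hydroxy-2-methylpropanoyl]oxy}-3-(3-hydroxyprop-1-en-2-yl)-4-methylcyclohexyl]prop-2-enoic acid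
Conditions: NaClO2, NaH2PO4, 2-methylbut-2-ene, t-BuOH/H2O, 0 °C
Reagents that add atoms: sodium chlorite [Na+].[O-]Cl=O
Why: Pinnick oxidation turns the 2-substituted acrolein into the acrylic acid under phosphate buffer without touching alcohols or (with the scavenger) alkenes; placed last, it releases the γ-hydroxy acid without exposure to strong acid, base or fluoride.

## Compound list

1 | tert-butyl(but-3-yn-1-yloxy)dimethylsilane | C#CCCO[Si](C)(C)C(C)(C)C | starting material
2 | [(1E)-4-(tert-butyldimethylsilyloxy)-2-methylbut-1-en-1-yl]dimethylaluminium | C[Al](C)/C=C(\C)CCO[Si](C)(C)C(C)(C)C | intermediate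
3 | (2E)-5-(tert-butyldimethylsilyloxy)-3-methylpent-2-en-1-ol | OC/C=C(\C)CCO[Si](C)(C)C(C)(C)C | intermediate
4 | itaconic anhydride (3-methylideneoxolane-2,5-dione) | C=C1CC(=O)OC1=O | starting material
5 | 4-{[(2E)-5-(tert-butyldimethylsilyloxy)-3-methylpent-2-en-1-yl]oxy}-2-methylidene-4-oxobutanoic acid | OC(=O)C(=C)CC(=O)OC/C=C(\C)CCO[Si](C)(C)C(C)(C)C | intermediate
6 | mixed anhydride of 5 with isobutyl hydrogen carbonate | CC(C)COC(=O)OC(=O)C(=C)CC(=O)OC/C=C(\C)CCO[Si](C)(C)C(C)(C)C | intermediate
7 | (2E)-5-(tert-butyldimethylsilyloxy)-3-methylpent-2-en-1-yl 3-(hydroxymethyl)but-3-enoate | OCC(=C)CC(=O)OC/C=C(\C)CCO[Si](C)(C)C(C)(C)C | intermediate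
8 | (2E)-5-(tert-butyldimethylsilyloxy)-3-methylpent-2-en-1-yl 3-[(triisopropylsilyloxy)methyl]but-3-enoate | CC(C)[Si](C(C)C)(C(C)C)OCC(=C)CC(=O)OC/C=C(\C)CCO[Si](C)(C)C(C)(C)C | intermediate
9 | E(O) boron ketene acetal of 8 with the (4R,5R)-1,3-bis{[3,5-bis(trifluoromethyl)phenyl]sulfonyl}-4,5-diphenyl-1,3,2-diazaborolidin-2-yl group on oxygen | C=C(CO[Si](C(C)C)(C(C)C)C(C)C)/C=C(/OB1N(S(=O)(=O)c2cc(cc(c2)C(F)(F)F)C(F)(F)F)[C@H](c2ccccc2)[C@@H](c2ccccc2)N1S(=O)(=O)c1cc(cc(c1)C(F)(F)F)C(F)(F)F)OC/C=C(\C)CCO[Si](C)(C)C(C)(C)C | intermediate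
10 | (2R,3S)-3-[2-(tert-butyldimethylsilyloxy)ethyl]-3-methyl-2-[3-(triisopropylsilyloxy)prop-1-en-2-yl]pent-4-enoic acid | C=C[C@](C)(CCO[Si](C)(C)C(C)(C)C)[C@@H](C(=O)O)C(=C)CO[Si](C(C)C)(C(C)C)C(C)C | intermediate
11 | (3R,4S)-4-ethenyl-4-methyl-3-[3-(triisopropylsilyloxy)prop-1-en-2-yl]oxan-2-one | C=C[C@]1(C)CCOC(=O)[C@H]1C(=C)CO[Si](C(C)C)(C(C)C)C(C)C | intermediate
12 | 3,3-diethoxyprop-1-yne | C#CC(OCC)OCC | starting material
13 | (5R,6S)-1,1-diethoxy-6-ethenyl-8-hydroxy-6-methyl-5-[3-(triisopropylsilyloxy)prop-1-en-2-yl]oct-2-yn-4-one | C=C[C@](C)(CCO)[C@@H](C(=O)C#CC(OCC)OCC)C(=C)CO[Si](C(C)C)(C(C)C)C(C)C | intermediate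
14 | (4S,5R,6S)-1,1-diethoxy-6-ethenyl-6-methyl-5-[3-(triisopropylsilyloxy)prop-1-en-2-yl]oct-2-yne-4,8-diol | C=C[C@](C)(CCO)[C@@H]([C@H](O)C#CC(OCC)OCC)C(=C)CO[Si](C(C)C)(C(C)C)C(C)C | intermediate
15 | disodium salt of the 2,5-dihydro-1,2-oxaluminole alanate formed from 14 (Al on C11 and O6, two 2-methoxyethoxy ligands, C8 alkoxide) | [Na+].[Na+].COCCO[Al-]1(OCCOC)O[C@@H]([C@@H](C(=C)CO[Si](C(C)C)(C(C)C)C(C)C)[C@](C)(C=C)CC[O-])C=C1C(OCC)OCC | intermediate
16 | (2Z,4S,5R,6S)-1,1-diethoxy-6-ethenyl-2-iodo-6-methyl-5-[3-(triisopropylsilyloxy)prop-1-en-2-yl]oct-2-ene-4,8-diol | C=C[C@](C)(CCO)[C@@H]([C@H](O)/C=C(\I)C(OCC)OCC)C(=C)CO[Si](C(C)C)(C(C)C)C(C)C | intermediate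
17 | (2E,4R,5R,6S)-1,1-diethoxy-6-ethenyl-6-methyl-2-[(4,4,5,5-tetramethyl-1,3,2-dioxaborolan-2-yl)methyl]-5-[3-(triisopropylsilyloxy)prop-1-en-2-yl]oct-2-ene-4,8-diol | C=C[C@](C)(CCO)[C@@H]([C@H](O)/C=C(\CB1OC(C)(C)C(C)(C)O1)C(OCC)OCC)C(=C)CO[Si](C(C)C)(C(C)C)C(C)C | intermediate
18 | (6R)-4-(diethoxymethyl)-6-{(1R,2S)-2-ethenyl-4-hydroxy-2-methyl-1-[3-(triisopropylsilyloxy)prop-1-en-2-yl]butyl}-3,6-dihydro-2H-1,2-oxaborinin-2-ol | C=C[C@](C)(CCO)[C@@H]([C@@H]1OB(O)CC(C(OCC)OCC)=C1)C(=C)CO[Si](C(C)C)(C(C)C)C(C)C | intermediate
19 | (6R)-4-(diethoxymethyl)-6-{(1R,2S)-2-ethenyl-2-methyl-4-oxo-1-[3-(triisopropylsilyloxy)prop-1-en-2-yl]butyl}-3,6-dihydro-2H-1,2-oxaborinin-2-ol | C=C[C@](C)(CC=O)[C@@H]([C@@H]1OB(O)CC(C(OCC)OCC)=C1)C(=C)CO[Si](C(C)C)(C(C)C)C(C)C | intermediate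
20 | (1R,5S,6R,7S,9R)-9-(3,3-diethoxyprop-1-en-2-yl)-7-ethenyl-7-methyl-6-[3-(triisopropylsilyloxy)prop-1-en-2-yl]-2,4-dioxa-3-borabicyclo[3.3.1]nonan-3-ol | C=C[C@]1(C)C[C@H]2OB(O)O[C@H]([C@@H]2C(=C)C(OCC)OCC)[C@H]1C(=C)CO[Si](C(C)C)(C(C)C)C(C)C | intermediate
21 | (1R,2R,3S,4R,5S)-2-(3,3-diethoxyprop-1-en-2-yl)-5-ethenyl-5-methyl-4-[3-(triisopropylsilyloxy)prop-1-en-2-yl]cyclohexane-1,3-diol | C=C[C@]1(C)C[C@@H](O)[C@@H](C(=C)C(OCC)OCC)[C@@H](O)[C@H]1C(=C)CO[Si](C(C)C)(C(C)C)C(C)C | intermediate
22 | methyl (2S)-3-hydroxy-2-methylpropanoate | COC(=O)[C@@H](C)CO | starting material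
23 | methyl (2S)-3-(tert-butyldimethylsilyloxy)-2-methylpropanoate | COC(=O)[C@@H](C)CO[Si](C)(C)C(C)(C)C | intermediate
24 | (2S)-3-(tert-butyldimethylsilyloxy)-2-methylpropanoic acid | OC(=O)[C@@H](C)CO[Si](C)(C)C(C)(C)C | intermediate
25 | (2S)-3-(tert-butyldimethylsilyloxy)-2-methylpropanoic 2,4,6-trichlorobenzoic anhydride | O=C(OC(=O)c1c(Cl)cc(Cl)cc1Cl)[C@@H](C)CO[Si](C)(C)C(C)(C)C | intermediate
26 | (1R,2S,3S,4R,5S)-2-(3,3-diethoxyprop-1-en-2-yl)-5-ethenyl-3-hydroxy-5-methyl-4-[3-(triisopropylsilyloxy)prop-1-en-2-yl]cyclohexyl (2S)-3-(tert-butyldimethylsilyloxy)-2-methylpropanoate | C=C[C@]1(C)C[C@@H](OC(=O)[C@@H](C)CO[Si](C)(C)C(C)(C)C)[C@@H](C(=C)C(OCC)OCC)[C@@H](O)[C@H]1C(=C)CO[Si](C(C)C)(C(C)C)C(C)C | intermediate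
27 | (1R,2S,3S,4R,5S)-5-ethenyl-3-hydroxy-4-(3-hydroxyprop-1-en-2-yl)-5-methyl-2-(3-oxoprop-1-en-2-yl)cyclohexyl (2S)-3-hydroxy-2-methylpropanoate | C=C[C@]1(C)C[C@@H](OC(=O)[C@@H](C)CO)[C@@H](C(=C)C=O)[C@@H](O)[C@H]1C(=C)CO | intermediate
28 | 2-[(1S,2S,3R,4S,6R)-4-ethenyl-2-hydroxy-6-{[(2S)-3-hydroxy-2-methylpropanoyl]oxy}-3-(3-hydroxyprop-1-en-2-yl)-4-methylcyclohexyl]prop-2-enoic acid | C=C[C@]1(C)C[C@@H](OC(=O)[C@@H](C)CO)[C@@H](C(=C)C(=O)O)[C@@H](O)[C@H]1C(=C)CO | target

## Step count and least certain steps

Total step count: 16. Longest linear sequence: 14 steps (steps 1–11 and 14–16); steps 12 and 13 prepare acid 24.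

**Step 11 (key step).** The ring C13–B bond of the oxaborinine overlaps poorly with the C7=C11 π bond, and the transition state carries the syn-axial contact between the C10 methyl and O6/O8. Allyl transfer may therefore be slow enough for the boron–O6 bond to exchange, and then untethered transfer (which gives C11 trans to O6) or hemiacetal formation between O6 and C8 would compete.

Fallback, known chemistry only, from 13 back to 26:
- Corey–Bakshi–Shibata reduction of 13 with the catalyst enantiomer that overrides the Felkin preference should give the C6 epimer of 14, F1.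
- Trans-hydroalumination and iodination as in step 9 should give the iodo diol F2.
- Oxidation of its 1,5-diol with TEMPO/PhI(OAc)2 should give the δ-lactone F3 (O6–C8), which i-Bu2AlH should reduce to the lactol F4.
- Coupling with CH2(Bpin)2 as in step 10, but keeping the pinacol, should give the allylboronate F5. Its open hydroxy-aldehyde form should cyclise on warming through the ordinary untethered chair transition state. There allylic 1,3-strain places O6 anti to the incoming C8, so the α-oriented O6 of this series sends C11 and O8 to the β face and the C6 epimer of 21, F6, should result.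
- Esterification of the C8 hydroxyl with 24 should give F7; Dess–Martin oxidation of the C6 hydroxyl should give ketone F8.
- Reduction with NaBH4/CeCl3 at −78 °C, where hydride can reach C6 only from the face opposite the axial C10 methyl and C8 acyloxy group, should give 26.

**Step 5.** The enolate may form with the wrong geometry (giving the C5 epimer), facial selectivity may be insufficient, or the rearrangement of the hindered trisubstituted allyl unit may be slow.

Fallback, from 8 back to 10: the classical Ireland–Claisen rearrangement through the E(O) trimethylsilyl ketene acetal F9 (LDA, Me3SiCl, THF, −78 → 23 °C) should give racemic acid, that is 10 together with its mirror image F11. Resolution by crystallisation of the salt F10 of 10 with 1-phenylethanamine (whichever enantiomer gives the less soluble salt) and acidification should return 10.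

**Step 8.** Facial selectivity may be poor or reversed if the alkenyl group on C5, not the quaternary C10, takes the anti position in the transition state; C5 may also epimerise through enolisation of the very acidic ynone.

Fallback: if the C6 epimer F1 predominates it is not discarded but carried through the fallback given for step 11, which starts from exactly that compound and returns at 26.

**Step 10.** The allylboron compound may protodeboronate in aqueous base or be oxidised during the periodate treatment, and ring closure to the hemiboronic ester may be incomplete.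

Fallback, from 16 back to 18: deprotonation of both hydroxyls with MeLi and iodine–lithium exchange with t-BuLi, then capture of the alkenyllithium by diisopropyl (chloromethyl)boronate. 1,2-Migration of the alkenyl group from boron to carbon with loss of chloride (Matteson homologation) and closure of the neighbouring alkoxide onto boron should give the cyclic isopropyl ester F12, which aqueous work-up hydrolyses to 18.

**Step 16.** Reversible hemiacetal formation between the C6 hydroxyl and the C12 aldehyde may divert the oxidation towards the lactone, and the product may lactonise or suffer acyl migration during isolation.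

Fallback, from 26 back to 28: silylation of the C6 hydroxyl (Et3SiOTf, 2,6-lutidine) should give F13. Neutral acetal cleavage (catalytic I2 in acetone) should give enal F14, which cannot form a hemiacetal. Pinnick oxidation should give acid F15, and HF·pyridine in THF/pyridine removes the three silyl groups to give 28.

## Further compounds

F1 | step 11 | (4R,5R,6S)-1,1-diethoxy-6-ethenyl-6-methyl-5-[3-(triisopropylsilyloxy)prop-1-en-2-yl]oct-2-yne-4,8-diol (C6 epimer of 14) | C=C[C@](C)(CCO)[C@@H]([C@@H](O)C#CC(OCC)OCC)C(=C)CO[Si](C(C)C)(C(C)C)C(C)C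
F2 | step 11 | C6 epimer of iodo diol 16 | C=C[C@](C)(CCO)[C@@H]([C@@H](O)/C=C(\I)C(OCC)OCC)C(=C)CO[Si](C(C)C)(C(C)C)C(C)C
F3 | step 11 | δ-lactone of F2, 4-ethenyl-6-[(1Z)-3,3-diethoxy-2-iodoprop-1-en-1-yl]-4-methyl-5-[3-(triisopropylsilyloxy)prop-1-en-2-yl]oxan-2-one | C=C[C@]1(C)CC(=O)O[C@@H](/C=C(\I)C(OCC)OCC)[C@H]1C(=C)CO[Si](C(C)C)(C(C)C)C(C)C
F4 | step 11 | lactol from F3 (oxan-2-ol, anomeric centre undefined) | C=C[C@]1(C)CC(O)O[C@@H](/C=C(\I)C(OCC)OCC)[C@H]1C(=C)CO[Si](C(C)C)(C(C)C)C(C)C
F5 | step 11 | pinacol allylboronate of lactol F4 | C=C[C@]1(C)CC(O)O[C@@H](/C=C(\CB2OC(C)(C)C(C)(C)O2)C(OCC)OCC)[C@H]1C(=C)CO[Si](C(C)C)(C(C)C)C(C)C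
F6 | step 11 | C6 epimer of diol 21 | C=C[C@]1(C)C[C@@H](O)[C@@H](C(=C)C(OCC)OCC)[C@H](O)[C@H]1C(=C)CO[Si](C(C)C)(C(C)C)C(C)C
F7 | step 11 | C6 epimer of ester 26 | C=C[C@]1(C)C[C@@H](OC(=O)[C@@H](C)CO[Si](C)(C)C(C)(C)C)[C@@H](C(=C)C(OCC)OCC)[C@H](O)[C@H]1C(=C)CO[Si](C(C)C)(C(C)C)C(C)C
F8 | step 11 | C6 ketone derived from F7 | C=C[C@]1(C)C[C@@H](OC(=O)[C@@H](C)CO[Si](C)(C)C(C)(C)C)[C@@H](C(=C)C(OCC)OCC)C(=O)[C@H]1C(=C)CO[Si](C(C)C)(C(C)C)C(C)C
F9 | step 5 | E(O) trimethylsilyl ketene acetal of 8 | C=C(CO[Si](C(C)C)(C(C)C)C(C)C)/C=C(/O[Si](C)(C)C)OC/C=C(\C)CCO[Si](C)(C)C(C)(C)C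
F10 | step 5 | 1-phenylethanaminium salt of 10 (the SMILES omits the configuration of the amine) | C=C[C@](C)(CCO[Si](C)(C)C(C)(C)C)[C@@H](C(=O)[O-])C(=C)CO[Si](C(C)C)(C(C)C)C(C)C.CC([NH3+])c1ccccc1
F11 | step 5 | (2S,3R) enantiomer of 10 | C=C[C@@](C)(CCO[Si](C)(C)C(C)(C)C)[C@H](C(=O)O)C(=C)CO[Si](C(C)C)(C(C)C)C(C)C
F0 | step 8 | none | none
F12 | step 10 | 2-isopropoxy analogue of 18 (cyclic isopropyl allylboronate) | C=C[C@](C)(CCO)[C@@H]([C@@H]1OB(OC(C)C)CC(C(OCC)OCC)=C1)C(=C)CO[Si](C(C)C)(C(C)C)C(C)C
F13 | step 16 | C6 triethylsilyl ether of 26 | C=C[C@]1(C)C[C@@H](OC(=O)[C@@H](C)CO[Si](C)(C)C(C)(C)C)[C@@H](C(=C)C(OCC)OCC)[C@@H](O[Si](CC)(CC)CC)[C@H]1C(=C)CO[Si](C(C)C)(C(C)C)C(C)C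
F14 | step 16 | enal from F13 | C=C[C@]1(C)C[C@@H](OC(=O)[C@@H](C)CO[Si](C)(C)C(C)(C)C)[C@@H](C(=C)C=O)[C@@H](O[Si](CC)(CC)CC)[C@H]1C(=C)CO[Si](C(C)C)(C(C)C)C(C)C
F15 | step 16 | tris-silylated acid from F14 | C=C[C@]1(C)C[C@@H](OC(=O)[C@@H](C)CO[Si](C)(C)C(C)(C)C)[C@@H](C(=C)C(=O)O)[C@@H](O[Si](CC)(CC)CC)[C@H]1C(=C)CO[Si](C(C)C)(C(C)C)C(C)C
A1 | alternative 1 | (1(10)E,4Z)-6,8,15-trihydroxygermacra-1(10),4,11(13)-trien-12-oic acid with the C6/C7/C8 configuration of the target | C/C1=C\CC/C(CO)=C/[C@H](O)[C@H](C(=C)C(=O)O)[C@H](O)C1
A2 | alternative 1 | 8-deacyl target (elemane triol acid) | C=C[C@]1(C)C[C@@H](O)[C@@H](C(=C)C(=O)O)[C@@H](O)[C@H]1C(=C)CO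
A3 | alternative 2 | 5-(tert-butyldimethylsilyloxy)-6-(3,3-diethoxyprop-1-en-2-yl)-3-methyl-4-[3-(triisopropylsilyloxy)prop-1-en-2-yl]cyclohex-2-en-1-one with the C5/C6/C7 configuration of the target | O=C1C=C(C)[C@H](C(=C)CO[Si](C(C)C)(C(C)C)C(C)C)[C@H](O[Si](C)(C)C(C)(C)C)[C@@H]1C(=C)C(OCC)OCC
A4 | alternative 2 | vinyl cuprate adduct of A3 (C8 ketone) | C=C[C@]1(C)CC(=O)[C@@H](C(=C)C(OCC)OCC)[C@@H](O[Si](C)(C)C(C)(C)C)[C@H]1C(=C)CO[Si](C(C)C)(C(C)C)C(C)C
A5 | alternative 3 | 3,5-dimethoxybenzoic acid | COc1cc(cc(OC)c1)C(=O)O
A6 | alternative 3 | 3,5-dimethoxy-1-methylcyclohexa-2,5-diene-1-carboxylic acid | COC1=CC(C)(C(=O)O)C=C(OC)C1
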